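**Strategy.** Ring C of the flavan is read as a hetero-Diels–Alder adduct: C4 is a lone methylene between aromatic C4a and C3, and O1–C2(aryl)–C3 maps onto a styrene. The key step joins three components, methyl 4-(benzyloxy)-2,6-dihydroxybenzoate, formaldehyde and 4-(benzyloxy)styrene, through an ortho-quinone methide (O1=C8a–C4a=C4) under a chiral Brønsted acid, forming C4–C3 and O1–C2 and setting C2. The precursor is mirror-symmetric; its ester blocks C8, keeps both hydroxyls equivalent and leaves later as CO2. A catalyst-controlled Friedel–Crafts addition of C8 to a vicinal triketone then sets the carbinol carbon, and debenzylation lets the flanked ketone ketalise with two phenols, the cis ring fusion relaying the ketal configuration.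

Key step: step 2

Remarks on the chemistry:
- Flavan numbering (O1, C2, C3, C4, C4a, C5–C8, C8a; rings A, B, C) is used for the 2-arylchroman unit. In the other half, "carbinol carbon" means the tertiary C–OH next to the ketone and "ketal carbon" the carbon bearing the 4-hydroxyphenyl group and two oxygens.
- The Friedel–Crafts adduct of step 7 is drawn as the open hydroxy diketone; in solution it should equilibrate with the five-membered hemiketal formed by the neighbouring 7-OH, which does not affect the route.
- 4-(Benzyloxy)styrene is taken as a catalogue monomer (otherwise one Wittig step from 4-(benzyloxy)benzaldehyde).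

Step 1
Reactants: 1 methyl 2,4,6-trihydroxybenzoate
Product: 2 methyl 4-(benzyloxy)-2,6-dihydroxybenzoate
Conditions: BnBr (1.05 equiv), KHCO3 (1.1 equiv), DMF, 40 °C
Reagents that add atoms: benzyl bromide, BrCc1ccccc1
Why: Williamson etherification: the 4-OH is the most acidic hydroxyl and the only one not hydrogen-bonded to the ester carbonyl, so one equivalent of benzyl bromide with a weak base should alkylate it alone, leaving a mirror-symmetric resorcinol whose two hydroxyls and two ring C–H positions are equivalent.

Step 2
Reactants: 2 methyl 4-(benzyloxy)-2,6-dihydroxybenzoate; 3 paraformaldehyde (formaldehyde source); 4 4-(benzyloxy)styrene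
Product: 7 methyl (2S)-5-(benzyloxy)-2-[4-(benzyloxy)phenyl]-7-hydroxy-3,4-dihydro-2H-chromene-8-carboxylate, via hydroxymethyl phenol 5 (not isolated), via ortho-quinone methide 6 (not isolated)
Conditions: 3 (1.1 equiv as (CH2O)n), 4 (3 equiv), chiral H8-BINOL-derived N-triflylphosphoramide bearing 3,3'-(2,4,6-triisopropylphenyl) groups (5 mol %), CHCl3, 5 Å MS, 0 °C
Reagents that add atoms: none
Why: Proposed new method: the acid depolymerises paraformaldehyde and promotes ortho-hydroxymethylation of 2 at either of its two equivalent ring C–H positions to give 5, which loses water to ortho-quinone methide 6; held by the catalyst through hydrogen bonds to the quinone methide carbonyl and the neighbouring ester carbonyl, 6 reacts with styrene 4 in an inverse-electron-demand oxa-[4+2] cycloaddition. The closest known reactions are the thermal or acid-promoted three-component chroman synthesis from phenols, paraformaldehyde and alkenes and the chiral N-triflylphosphoramide-catalysed [4+2] cycloaddition of ortho-quinone methides (from 2-hydroxybenzyl alcohols) with styrenes; untested is their merger on an unsubstituted methide. Ring C is closed by a concerted but asynchronous [4+2] closure in which the C4–C3 bond (methide carbon to the styrene terminus) leads and the O1–C2 bond follows. C2, the only new stereocenter, is under catalyst control: the chiral anion shields one enantiotopic face of the planar heterodiene while the aryl group sits endo, and the catalyst antipode that gives (2S) is used. Regiochemistry is secured by the substrate, since the 4-O-benzyl ether allows quinone methide formation only towards the hydroxyl next to the ester and the styrene adds with its terminus to the electrophilic methide carbon, giving the 2-aryl and not the 3-aryl chroman. The selectivity still needed, cycloaddition ahead of styrene oligomerisation and of methylene-bridged dimer formation, is sought with excess 4, low temperature and slow release of formaldehyde.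

Step 3
Reactants: 7 methyl (2S)-5-(benzyloxy)-2-[4-(benzyloxy)phenyl]-7-hydroxy-3,4-dihydro-2H-chromene-8-carboxylate
Product: 9 (2S)-5-(benzyloxy)-2-[4-(benzyloxy)phenyl]-3,4-dihydro-2H-chromen-7-ol, via carboxylic acid 8 (not isolated)
Conditions: KOH, DMSO–H2O, 90 °C; then AcOH to pH 5, 80 °C
Reagents that add atoms: none
Why: Saponification of the hindered salicylate followed by protodecarboxylation (ipso protonation of the 2,4,6-trioxygenated benzoic acid and loss of CO2) frees C8; C2 should be untouched because its 4'-oxygen stays benzylated, so no quinone methide ring opening is possible in base.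

Step 4
Reactants: 10 2',4',6'-trihydroxyacetophenone
Product: 11 1-[2,4,6-tris(benzyloxy)phenyl]ethan-1-one
Conditions: BnBr (3.6 equiv), K2CO3, DMF, 80 °C
Reagents that add atoms: benzyl bromide, BrCc1ccccc1
Why: Williamson etherification: excess benzyl bromide and carbonate at 80 °C alkylate all three phenols, including the two hydrogen-bonded ortho hydroxyls, so that no free phenol can later add to the triketone.

Step 5
Reactants: 11 1-[2,4,6-tris(benzyloxy)phenyl]ethan-1-one; 12 methyl 4-(benzyloxy)benzoate
Product: 13 1-[4-(benzyloxy)phenyl]-3-[2,4,6-tris(benzyloxy)phenyl]propane-1,3-dione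
Conditions: NaH (2.5 equiv), THF, reflux; then aq. HCl
Reagents that add atoms: none
Why: Crossed Claisen condensation: the methyl ketone enolate of 11 is acylated on carbon by the non-enolisable ester 12, and deprotonation of the 1,3-diketone by the second equivalent of hydride drives the equilibrium.

Step 6
Reactants: 13 1-[4-(benzyloxy)phenyl]-3-[2,4,6-tris(benzyloxy)phenyl]propane-1,3-dione
Product: 14 1-[4-(benzyloxy)phenyl]-3-[2,4,6-tris(benzyloxy)phenyl]propane-1,2,3-trione
Conditions: Dess–Martin periodinane (2.5 equiv), pyridine, CH2Cl2, rt; dried azeotropically before use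
Reagents that add atoms: Dess–Martin periodinane, CC(=O)OI1(OC(C)=O)(OC(C)=O)OC(=O)c2ccccc12
Why: Dess–Martin oxidation of an enolised 1,3-diketone to the vicinal tricarbonyl (two successive two-electron oxidations at the doubly activated methylene); benzyl ethers and the arenes should be inert to the reagent at room temperature.

Step 7
Reactants: 9 (2S)-5-(benzyloxy)-2-[4-(benzyloxy)phenyl]-3,4-dihydro-2H-chromen-7-ol; 14 1-[4-(benzyloxy)phenyl]-3-[2,4,6-tris(benzyloxy)phenyl]propane-1,2,3-trione
Product: 15 (2S)-2-[(2S)-5-(benzyloxy)-2-[4-(benzyloxy)phenyl]-7-hydroxy-3,4-dihydro-2H-chromen-8-yl]-1-[4-(benzyloxy)phenyl]-2-hydroxy-3-[2,4,6-tris(benzyloxy)phenyl]propane-1,3-dione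
Conditions: quinidine- or quinine-derived 3,5-bis(trifluoromethyl)phenyl squaramide (10 mol %; whichever pseudoenantiomer proves to be the one giving the (S)-carbinol), toluene, 4 Å MS, −20 °C
Reagents that add atoms: none
Why: Proposed new method: the squaramide N–H groups bind the central, most electrophilic carbonyl of 14 while the quinuclidine nitrogen hydrogen-bonds the 7-OH of 9, so that the ortho carbon C8 is delivered to one enantiotopic face in a Friedel–Crafts hydroxyalkylation followed by rearomatisation; the closest known reactions are the uncatalysed addition of phenols to vicinal tricarbonyl compounds and cinchona squaramide- or thiourea-catalysed enantioselective ortho-hydroxyalkylations of electron-rich phenols and naphthols with isatins and trifluoropyruvates. The new carbinol stereocenter is set by the catalyst (the remote C2 should exert no influence), which must tell the bulky 2,4,6-tris(benzyloxy)benzoyl flank from the 4-(benzyloxy)benzoyl flank, and C8 is preferred over C6 because it is flanked by the small ring oxygen whereas the 5-benzyloxy group, turned away from the C4 methylene, shields C6. The (S) descriptor of this carbon in 15 becomes (R) in 17 only because ring closure changes the CIP priorities.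

Step 8
Reactants: 15 (2S)-2-[(2S)-5-(benzyloxy)-2-[4-(benzyloxy)phenyl]-7-hydroxy-3,4-dihydro-2H-chromen-8-yl]-1-[4-(benzyloxy)phenyl]-2-hydroxy-3-[2,4,6-tris(benzyloxy)phenyl]propane-1,3-dione
Product: 17 target CNP0208300.2, via debenzylated hydroxy diketone 16 (not isolated)
Conditions: H2 (1 atm), Pd/C (10 wt %), EtOAc–MeOH, rt; filter; PPTS (cat.), MeCN, 4 Å MS, rt
Reagents that add atoms: none
Why: Hydrogenolysis cleaves the six O-benzyl groups to give 16, in which the 4-hydroxybenzoyl carbonyl is flanked by the flavan 7-OH and an ortho-OH of the trihydroxybenzoyl ring; acid-catalysed double ketalisation (via a hemiketal and a 2-aryl oxocarbenium ion) closes the dihydrofuran and pyranone rings, and because a five/six bicyclic ketal at these two carbons can only be cis-fused, the (R) ketal carbon follows from the carbinol carbon set in step 7.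

**Compound list**

1 | methyl 2,4,6-trihydroxybenzoate | COC(=O)c1c(O)cc(O)cc1O | starting material
2 | methyl 4-(benzyloxy)-2,6-dihydroxybenzoate | COC(=O)c1c(O)cc(OCc2ccccc2)cc1O | intermediate
3 | paraformaldehyde (formaldehyde source) | C=O | starting material
4 | 4-(benzyloxy)styrene | C=Cc1ccc(OCc2ccccc2)cc1 | starting material
5 | methyl 4-(benzyloxy)-2,6-dihydroxy-3-(hydroxymethyl)benzoate (not isolated) | COC(=O)c1c(O)cc(OCc2ccccc2)c(CO)c1O | intermediate
6 | methyl 4-(benzyloxy)-2-hydroxy-5-methylidene-6-oxocyclohexa-1,3-diene-1-carboxylate, the ortho-quinone methide (not isolated) | COC(=O)C1=C(O)C=C(OCc2ccccc2)C(=C)C1=O | intermediate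
7 | methyl (2S)-5-(benzyloxy)-2-[4-(benzyloxy)phenyl]-7-hydroxy-3,4-dihydro-2H-chromene-8-carboxylate | COC(=O)c1c(O)cc(OCc2ccccc2)c2c1O[C@H](c1ccc(OCc3ccccc3)cc1)CC2 | intermediate
8 | (2S)-5-(benzyloxy)-2-[4-(benzyloxy)phenyl]-7-hydroxy-3,4-dihydro-2H-chromene-8-carboxylic acid (not isolated) | OC(=O)c1c(O)cc(OCc2ccccc2)c2c1O[C@H](c1ccc(OCc3ccccc3)cc1)CC2 | intermediate
9 | (2S)-5-(benzyloxy)-2-[4-(benzyloxy)phenyl]-3,4-dihydro-2H-chromen-7-ol | Oc1cc(OCc2ccccc2)c2c(c1)O[C@H](c1ccc(OCc3ccccc3)cc1)CC2 | intermediate
10 | 2',4',6'-trihydroxyacetophenone | CC(=O)c1c(O)cc(O)cc1O | starting material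
11 | 1-[2,4,6-tris(benzyloxy)phenyl]ethan-1-one | CC(=O)c1c(OCc2ccccc2)cc(OCc2ccccc2)cc1OCc1ccccc1 | intermediate
12 | methyl 4-(benzyloxy)benzoate | COC(=O)c1ccc(OCc2ccccc2)cc1 | starting material
13 | 1-[4-(benzyloxy)phenyl]-3-[2,4,6-tris(benzyloxy)phenyl]propane-1,3-dione | O=C(CC(=O)c1ccc(OCc2ccccc2)cc1)c1c(OCc2ccccc2)cc(OCc2ccccc2)cc1OCc1ccccc1 | intermediate
14 | 1-[4-(benzyloxy)phenyl]-3-[2,4,6-tris(benzyloxy)phenyl]propane-1,2,3-trione | O=C(C(=O)C(=O)c1ccc(OCc2ccccc2)cc1)c1c(OCc2ccccc2)cc(OCc2ccccc2)cc1OCc1ccccc1 | intermediate
15 | (2S)-2-[(2S)-5-(benzyloxy)-2-[4-(benzyloxy)phenyl]-7-hydroxy-3,4-dihydro-2H-chromen-8-yl]-1-[4-(benzyloxy)phenyl]-2-hydroxy-3-[2,4,6-tris(benzyloxy)phenyl]propane-1,3-dione | O[C@](C(=O)c1c(OCc2ccccc2)cc(OCc2ccccc2)cc1OCc1ccccc1)(C(=O)c1ccc(OCc2ccccc2)cc1)c1c(O)cc(OCc2ccccc2)c2c1O[C@H](c1ccc(OCc3ccccc3)cc1)CC2 | intermediate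
16 | (2S)-2-[(2S)-5,7-dihydroxy-2-(4-hydroxyphenyl)-3,4-dihydro-2H-chromen-8-yl]-2-hydroxy-1-(4-hydroxyphenyl)-3-(2,4,6-trihydroxyphenyl)propane-1,3-dione (not isolated) | O[C@](C(=O)c1c(O)cc(O)cc1O)(C(=O)c1ccc(O)cc1)c1c(O)cc(O)c2c1O[C@H](c1ccc(O)cc1)CC2 | intermediate
17 | CNP0208300.2: (2S)-flavan fused through its 7-O and C8 to a cis-fused dihydrobenzofuro-chromanone, ketal carbon (R), carbinol carbon (R) | O=C1c2c(O)cc(O)cc2O[C@@]2(c3ccc(O)cc3)Oc3cc(O)c4c(c3[C@@]12O)O[C@H](c1ccc(O)cc1)CC4 | target

**Step count.** Total: 8 steps. Longest linear sequence: 5 steps (steps 1, 2, 3, 7, 8; the triketone branch, steps 4, 5, 6, 7, 8, is equally long).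

**Steps most likely to fail**

1. Step 2 (Proposed new method). The chiral acid may discriminate poorly between the two faces of an unsubstituted quinone methide, so that C2 forms with low enantioselectivity. The electron-rich styrene may also oligomerise under acid, and the quinone methide may be intercepted by a second molecule of 2 or react a second time at C6 of the product. Fallback with known chemistry, from 2 back to 7: an achiral acid-catalysed three-component cycloaddition of 2, paraformaldehyde and commercial 1-(benzyloxy)-4-ethynylbenzene (TsOH·H2O cat., 1,2-dichloroethane, 60 °C) should give the flav-2-ene methyl 5-(benzyloxy)-2-[4-(benzyloxy)phenyl]-7-hydroxy-4H-chromene-8-carboxylate F1. Ring C is still closed through the C3–C4 bond in a quinone methide cycloaddition, but no stereocenter is formed. C2 is then set by asymmetric hydrogenation of the C2=C3 enol ether with [Ir(cod)(L)][B(C6H3(CF3)2)4], L = 4-tert-butyl-2-[2-(diphenylphosphino)phenyl]-4,5-dihydrooxazole in the antipode giving (2S) (H2 50 bar, CH2Cl2), a known way to 2-arylchromans, which returns the route to 7.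

2. Step 7 (Proposed new method). Facial discrimination at the central carbonyl of the triketone may be poor, because the catalyst has to distinguish two aroyl flanks. Attack may also leak to C6, and the basic catalyst may trigger acyl migration in the 2-hydroxy-1,3-diketone. Fallback with known chemistry, from 9 and 14 back to 15: the uncatalysed aromatic hydroxyalkylation of phenols by vicinal tricarbonyls (AcOH, CH2Cl2, rt) should give 15 together with its (R)-carbinol epimer F2. The two are diastereomers because of the (2S) flavan centre and would be separated by chromatography; stereocontrol by catalyst is thus replaced by separation, and the route continues from 15.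

3. Step 8. Hydrogenolysis may over-reduce (cleavage of the benzylic C2–O1 bond of the flavan, reduction of an aryl ketone), and the seven-fold phenol 16 may ketalise incompletely or decompose on handling. Fallback, from 15 back to 17: chelation-controlled cleavage of one benzyl ether ortho to the ketone (MgBr2·OEt2, toluene–Et2O, 60 °C) should give the mono-phenol (2S)-1-[2,4-bis(benzyloxy)-6-hydroxyphenyl]-3-[4-(benzyloxy)phenyl]-2-[(2S)-5-(benzyloxy)-2-[4-(benzyloxy)phenyl]-7-hydroxy-3,4-dihydro-2H-chromen-8-yl]-2-hydroxypropane-1,3-dione F3. This is ketalised (PPTS, MeCN, 4 Å MS) to the penta-O-benzyl ether of the target F4, in which the rings are already closed and the reactive ketone is masked. Hydrogenolysis of the five remaining benzyl ethers (H2, Pd(OH)2/C, EtOAc–MeOH) then gives 17.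

Further compounds
F1 | step 2 | methyl 5-(benzyloxy)-2-[4-(benzyloxy)phenyl]-7-hydroxy-4H-chromene-8-carboxylate | COC(=O)c1c(O)cc(OCc2ccccc2)c2c1OC(c1ccc(OCc3ccccc3)cc1)=CC2
F2 | step 7 | (2R)-2-[(2S)-5-(benzyloxy)-2-[4-(benzyloxy)phenyl]-7-hydroxy-3,4-dihydro-2H-chromen-8-yl]-1-[4-(benzyloxy)phenyl]-2-hydroxy-3-[2,4,6-tris(benzyloxy)phenyl]propane-1,3-dione (carbinol epimer of 15) | O[C@@](C(=O)c1c(OCc2ccccc2)cc(OCc2ccccc2)cc1OCc1ccccc1)(C(=O)c1ccc(OCc2ccccc2)cc1)c1c(O)cc(OCc2ccccc2)c2c1O[C@H](c1ccc(OCc3ccccc3)cc1)CC2
F3 | step 8 | (2S)-1-[2,4-bis(benzyloxy)-6-hydroxyphenyl]-3-[4-(benzyloxy)phenyl]-2-[(2S)-5-(benzyloxy)-2-[4-(benzyloxy)phenyl]-7-hydroxy-3,4-dihydro-2H-chromen-8-yl]-2-hydroxypropane-1,3-dione | O[C@](C(=O)c1c(O)cc(OCc2ccccc2)cc1OCc1ccccc1)(C(=O)c1ccc(OCc2ccccc2)cc1)c1c(O)cc(OCc2ccccc2)c2c1O[C@H](c1ccc(OCc3ccccc3)cc1)CC2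
F4 | step 8 | penta-O-benzyl ether of 17 (benzyl on both remaining phenols of the chromanone ring, on both 4-hydroxyphenyl groups and on the flavan 5-OH) | O=C1c2c(OCc3ccccc3)cc(OCc3ccccc3)cc2O[C@@]2(c3ccc(OCc4ccccc4)cc3)Oc3cc(OCc4ccccc4)c4c(c3[C@@]12O)O[C@H](c1ccc(OCc3ccccc3)cc1)CC4
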